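**Plan**

- Locants used throughout: ring C1 (C=O), C2=C3, C4 (OMe), C5, C6 (quaternary); side chain C7 (CH–CH3) and C8 (CH–OH, aryl).
- Retrosynthesis cuts, in order: the C8–O silyl and C4–O–CH3 bonds, the ring bond C3–C4, C1–C2, the two C6–CH2 bonds, and last C7–C8.
- Forward: syn-crotylboration of veratraldehyde, then a temporary γ-lactone ring (O, C1, C6, C7, C8), two enolate alkylations at C6, opening of the lactone by acetylide (C1–C2), and closure of the cyclohexenone ring last at C3–C4.
- Enabling feature: in the 4-methoxycyclohex-2-enone ring, C3 (enone β-carbon) and C4 (an aldehyde carbon in disguise) are both acceptor carbons and C2=C3 is cis. A (Z)-β-iodoenone converted into a C3 vinylchromium reverses the polarity of C3 and joins it to the C4 aldehyde.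
- Stereochemistry: C7 and C8 from the catalyst-controlled crotylboration; C6 from allylation anti to the cis C7-methyl/C8-aryl pair of the lactone; C4 from the ring closure under control of C6.

Key step: step 10

Assumption: the (R)-enantiomer of TRIP is taken to send allyl- and crotylboronates to the Re face of aryl aldehydes, so the (S)-acid is used to reach (S) at C8; if the sense were opposite, the antipodal acid would be used.

**Route**

Step 1
Reactants: 1 3,4-dimethoxybenzaldehyde; 2 (Z)-crotylboronic acid pinacol ester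
Product: 3 (1S,2R)-1-(3,4-dimethoxyphenyl)-2-methylbut-3-en-1-ol
Conditions: (S)-TRIP [(S)-3,3'-bis(2,4,6-triisopropylphenyl)-1,1'-binaphthyl-2,2'-diyl hydrogen phosphate] (5 mol %), 4 Å MS, toluene, −30 °C; aq. NaHCO3 work-up
Reagents that add atoms: none
Why: Chiral phosphoric acid-catalysed crotylboration through a closed chair six-membered transition state, in which the (Z)-crotyl geometry should translate into the syn relationship of C8–OH and C7–CH3 and the (S)-acid should deliver the crotyl group to the Si face of the aldehyde, setting (S) at C8 and (R) at C7.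

Step 2
Reactants: 3 (1S,2R)-1-(3,4-dimethoxyphenyl)-2-methylbut-3-en-1-ol
Product: 5 (1S,2R)-1-(3,4-dimethoxyphenyl)-2-methylbutane-1,4-diol, via alkylborane 4 (not isolated)
Conditions: 9-BBN, THF, 0 → 23 °C; then NaOH, H2O2, 0 → 23 °C
Reagents that add atoms: hydrogen peroxide, OO; 9-borabicyclo[3.3.1]nonane (9-BBN), B1C2CCCC1CCC2 (its atoms remain only in 4)
Why: Hydroboration–oxidation, in which the bulky borane should add anti-Markovnikov to the monosubstituted alkene and the C–B bond is oxidised with retention, giving the primary alcohol without touching C7 or C8.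

Step 3
Reactants: 5 (1S,2R)-1-(3,4-dimethoxyphenyl)-2-methylbutane-1,4-diol
Product: 8 (4R,5S)-5-(3,4-dimethoxyphenyl)-4-methyldihydrofuran-2(3H)-one, via hydroxy aldehyde 6 (not isolated), via lactol 7 (not isolated)
Conditions: TEMPO (2,2,6,6-tetramethylpiperidin-1-oxyl, 20 mol %), PhI(OAc)2 (2.5 equiv), CH2Cl2, 23 °C
Reagents that add atoms: none
Why: Oxidative lactonisation of a 1,4-diol, in which the oxoammonium oxidant should select the primary alcohol, aldehyde 6 closes onto the C8 hydroxyl to lactol 7, and 7 is oxidised on to the γ-lactone, so the temporary ring O–C1–C6–C7–C8 forms with the cis C7-methyl/C8-aryl relationship untouched.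

Step 4
Reactants: 8 (4R,5S)-5-(3,4-dimethoxyphenyl)-4-methyldihydrofuran-2(3H)-one
Product: 10 (3R,4R,5S)-5-(3,4-dimethoxyphenyl)-4-methyl-3-(prop-2-en-1-yl)dihydrofuran-2(3H)-one, via lithium enolate 9 (not isolated)
Conditions: LDA (LiN(i-Pr)2), THF, −78 °C; then allyl bromide, −78 → −30 °C
Reagents that add atoms: allyl bromide, C=CCBr; lithium diisopropylamide, [Li]N(C(C)C)C(C)C (lithium remains only in 9)
Why: Enolate alkylation with a reactive allylic halide, in which allyl should enter anti to the C7 methyl group, although the configuration at C6 is of no consequence here because C6 is made planar again in step 6.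

Step 5
Reactants: 10 (3R,4R,5S)-5-(3,4-dimethoxyphenyl)-4-methyl-3-(prop-2-en-1-yl)dihydrofuran-2(3H)-one
Product: 13 (3R,4R,5S)-3-(2,2-dimethoxyethyl)-5-(3,4-dimethoxyphenyl)-4-methyldihydrofuran-2(3H)-one, via ozonide 11 (not isolated), via aldehyde 12 (not isolated)
Conditions: O3, CH2Cl2, −78 °C (Sudan Red 7B end point); Me2S, −78 → 23 °C; then MeOH, HC(OMe)3, PPTS (pyridinium p-toluenesulfonate), 23 °C
Reagents that add atoms: ozone, [O-][O+]=O (its oxygen remains only in 11 and 12); methanol, CO; trimethyl orthoformate, COC(OC)OC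
Why: Ozonolysis followed by acetal formation, in which ozone should cleave the only alkene much faster than it attacks the dimethoxyarene, reduction of ozonide 11 gives aldehyde 12, and acid-catalysed acetalisation with orthoformate as water scavenger masks C4 as the dimethyl acetal for the enolate and acetylide steps.

Step 6
Reactants: 13 (3R,4R,5S)-3-(2,2-dimethoxyethyl)-5-(3,4-dimethoxyphenyl)-4-methyldihydrofuran-2(3H)-one
Product: 15 (3S,4R,5S)-3-(2,2-dimethoxyethyl)-5-(3,4-dimethoxyphenyl)-4-methyl-3-(prop-2-en-1-yl)dihydrofuran-2(3H)-one, via lithium enolate 14 (not isolated)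
Conditions: LDA (LiN(i-Pr)2), THF, −78 °C; then allyl bromide, DMPU, −78 → 0 °C
Reagents that add atoms: allyl bromide, C=CCBr; lithium diisopropylamide, [Li]N(C(C)C)C(C)C (lithium remains only in 14)
Why: Diastereoselective enolate alkylation, in which enolate 14 is flat at C6 and allyl bromide should approach from the face opposite the cis-disposed C7 methyl and C8 aryl groups, placing allyl trans to them and the acetal arm cis, which sets the quaternary (S) centre at C6.

Step 7
Reactants: 15 (3S,4R,5S)-3-(2,2-dimethoxyethyl)-5-(3,4-dimethoxyphenyl)-4-methyl-3-(prop-2-en-1-yl)dihydrofuran-2(3H)-one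
Product: 16 (4S)-4-(2,2-dimethoxyethyl)-4-[(1S,2R)-1-(3,4-dimethoxyphenyl)-1-hydroxypropan-2-yl]hept-6-en-1-yn-3-one
Conditions: HC≡CLi (from acetylene, n-BuLi, THF, −78 °C), −78 → −40 °C; AcOH, −78 °C
Reagents that add atoms: lithium acetylide, [Li]C#C
Why: Acetylide addition to a lactone, in which the small lithium acetylide should add once to the C1 carbonyl because the tetrahedral lithium hemiketal is stable at low temperature and C6 has no proton to lose, so the cold acidic quench releases the ynone and the free C8 hydroxyl and opens the temporary ring.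

Step 8
Reactants: 16 (4S)-4-(2,2-dimethoxyethyl)-4-[(1S,2R)-1-(3,4-dimethoxyphenyl)-1-hydroxypropan-2-yl]hept-6-en-1-yn-3-one
Product: 19 (3S)-3-[(1S,2R)-1-(3,4-dimethoxyphenyl)-1-(triethylsilyloxy)propan-2-yl]-4-oxo-3-(prop-2-en-1-yl)hex-5-ynal, via silyl ether acetal 17 (not isolated), via pyridinium salt 18 (not isolated)
Conditions: TESOTf, 2,6-lutidine, CH2Cl2, −78 → 0 °C; then H2O, 23 °C
Reagents that add atoms: triethylsilyl triflate, CC[Si](CC)(CC)OS(=O)(=O)C(F)(F)F; water, O; 2,6-lutidine, Cc1cccc(C)n1 (remains only in 18)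
Why: Silyl triflate–lutidine silylation and acetal cleavage, in which the open-chain C8 carbinol should be silylated at low temperature to 17, warming ionises the dimethyl acetal to an oxocarbenium ion that lutidine traps as pyridinium salt 18, and water hydrolyses 18 to the aldehyde without a Brønsted acid that could ionise the electron-rich benzylic C8–O bond.

Step 9
Reactants: 19 (3S)-3-[(1S,2R)-1-(3,4-dimethoxyphenyl)-1-(triethylsilyloxy)propan-2-yl]-4-oxo-3-(prop-2-en-1-yl)hex-5-ynal
Product: 20 (3S,5Z)-3-[(1S,2R)-1-(3,4-dimethoxyphenyl)-1-(triethylsilyloxy)propan-2-yl]-6-iodo-4-oxo-3-(prop-2-en-1-yl)hex-5-enal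
Conditions: LiI, AcOH, MeCN, 23 °C, dark
Reagents that add atoms: lithium iodide, [Li+].[I-]
Why: Hydrohalogenation of an activated alkyne, in which conjugate addition of iodide to the ynone and protonation of the allenolate anti to iodine should give the (Z)-β-iodoenone with C3–I cis to the C1 carbonyl, as the six-membered ring demands.

Step 10
Reactants: 20 (3S,5Z)-3-[(1S,2R)-1-(3,4-dimethoxyphenyl)-1-(triethylsilyloxy)propan-2-yl]-6-iodo-4-oxo-3-(prop-2-en-1-yl)hex-5-enal
Product: 21 (4S,6S)-6-[(1S,2R)-1-(3,4-dimethoxyphenyl)-1-(triethylsilyloxy)propan-2-yl]-4-hydroxy-6-(prop-2-en-1-yl)cyclohex-2-en-1-one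
Conditions: CrCl2 (6 equiv), NiCl2 (2 mol %), degassed DMSO (0.005 M), 23 °C; aq. work-up
Reagents that add atoms: none
Why: Zerovalent nickel, formed from NiCl2 and CrCl2, should insert into the C3–I bond, the vinylnickel species transmetallates to trivalent chromium, and the C3 vinylchromium adds to the C4 aldehyde, so that C3, by nature the acceptor β-carbon of the enone, reacts as a donor. The closest known reaction type is the intramolecular Nozaki–Hiyama–Kishi coupling of alkenyl iodides, β-iodoenones included, with aldehydes. The cyclohexenone ring closes in a 6-exo-trig mode, C3 attacking the carbonyl carbon C4 whose oxygen stays outside the ring. The new C4 stereocentre is controlled by the C6 quaternary centre: in the half-chair transition state the aldehyde oxygen must lie pseudo-equatorial to reach the chromium on C3, and the branched C7 side chain should prefer the equatorial position at C6 over allyl, which places O4 cis to the side chain and gives (4S). The step needs chemoselectivity for the aldehyde over the C1 ketone, the silyl ether and the allyl group, which the low basicity and aldehyde selectivity of organochromium reagents secure, and it needs the (Z) geometry fixed in step 9, since only the cis-iodoenone can reach C4; high dilution suppresses intermolecular coupling.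

Step 11
Reactants: 21 (4S,6S)-6-[(1S,2R)-1-(3,4-dimethoxyphenyl)-1-(triethylsilyloxy)propan-2-yl]-4-hydroxy-6-(prop-2-en-1-yl)cyclohex-2-en-1-one
Product: 22 (4S,6S)-6-[(1S,2R)-1-(3,4-dimethoxyphenyl)-1-(triethylsilyloxy)propan-2-yl]-4-methoxy-6-(prop-2-en-1-yl)cyclohex-2-en-1-one
Conditions: MeI, Ag2O, 4 Å MS, Et2O, 35 °C, dark
Reagents that add atoms: iodomethane, CI
Why: Purdie methylation, in which the near-neutral Ag2O/MeI system should etherify the unhindered allylic C4 hydroxyl without isomerising the γ-hydroxy enone, while the C8 oxygen is blocked as its silyl ether and the C4 configuration is kept because the C–O bond is not broken.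

Step 12
Reactants: 22 (4S,6S)-6-[(1S,2R)-1-(3,4-dimethoxyphenyl)-1-(triethylsilyloxy)propan-2-yl]-4-methoxy-6-(prop-2-en-1-yl)cyclohex-2-en-1-one
Product: 23 (4S,6S)-6-[(1S,2R)-1-(3,4-dimethoxyphenyl)-1-hydroxypropan-2-yl]-4-methoxy-6-(prop-2-en-1-yl)cyclohex-2-en-1-one
Conditions: HF·pyridine, pyridine, THF, 0 → 23 °C
Reagents that add atoms: none
Why: Silyl ether deprotection, in which buffered fluoride should cleave the Si–O bond of the triethylsilyl ether and leave the enone, the allylic methyl ether and the benzylic carbinol intact.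

**Compound list**

1 | 3,4-dimethoxybenzaldehyde (veratraldehyde) | COc1ccc(C=O)cc1OC | starting material
2 | (Z)-crotylboronic acid pinacol ester, 2-[(2Z)-but-2-en-1-yl]-4,4,5,5-tetramethyl-1,3,2-dioxaborolane | C/C=C\CB1OC(C)(C)C(C)(C)O1 | starting material
3 | (1S,2R)-1-(3,4-dimethoxyphenyl)-2-methylbut-3-en-1-ol | C=C[C@@H](C)[C@H](O)c1ccc(OC)c(OC)c1 | intermediate
4 | (1S,2R)-4-(9-borabicyclo[3.3.1]nonan-9-yl)-1-(3,4-dimethoxyphenyl)-2-methylbutan-1-ol | C(C[C@@H](C)[C@H](O)c1ccc(OC)c(OC)c1)B1C2CCCC1CCC2 | intermediate (not isolated)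
5 | (1S,2R)-1-(3,4-dimethoxyphenyl)-2-methylbutane-1,4-diol | OCC[C@@H](C)[C@H](O)c1ccc(OC)c(OC)c1 | intermediate
6 | (3R,4S)-4-(3,4-dimethoxyphenyl)-4-hydroxy-3-methylbutanal | O=CC[C@@H](C)[C@H](O)c1ccc(OC)c(OC)c1 | intermediate (not isolated)
7 | (4R,5S)-5-(3,4-dimethoxyphenyl)-4-methyltetrahydrofuran-2-ol, both anomers | OC1C[C@@H](C)[C@@H](c2ccc(OC)c(OC)c2)O1 | intermediate (not isolated)
8 | (4R,5S)-5-(3,4-dimethoxyphenyl)-4-methyldihydrofuran-2(3H)-one, methyl and aryl cis | O=C1C[C@@H](C)[C@@H](c2ccc(OC)c(OC)c2)O1 | intermediate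
9 | lithium enolate of 8, lithium (2S,3R)-2-(3,4-dimethoxyphenyl)-3-methyl-2,3-dihydrofuran-5-olate | [Li]OC1=C[C@@H](C)[C@@H](c2ccc(OC)c(OC)c2)O1 | intermediate (not isolated)
10 | (3R,4R,5S)-5-(3,4-dimethoxyphenyl)-4-methyl-3-(prop-2-en-1-yl)dihydrofuran-2(3H)-one | O=C1[C@H](CC=C)[C@@H](C)[C@@H](c2ccc(OC)c(OC)c2)O1 | intermediate
11 | (3R,4R,5S)-5-(3,4-dimethoxyphenyl)-4-methyl-3-(1,2,4-trioxolan-3-ylmethyl)dihydrofuran-2(3H)-one, both epimers at the trioxolane carbon | O=C1[C@H](CC2OCOO2)[C@@H](C)[C@@H](c3ccc(OC)c(OC)c3)O1 | intermediate (not isolated)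
12 | 2-[(3R,4R,5S)-5-(3,4-dimethoxyphenyl)-4-methyl-2-oxotetrahydrofuran-3-yl]acetaldehyde | O=C1[C@H](CC=O)[C@@H](C)[C@@H](c2ccc(OC)c(OC)c2)O1 | intermediate (not isolated)
13 | (3R,4R,5S)-3-(2,2-dimethoxyethyl)-5-(3,4-dimethoxyphenyl)-4-methyldihydrofuran-2(3H)-one | O=C1[C@H](CC(OC)OC)[C@@H](C)[C@@H](c2ccc(OC)c(OC)c2)O1 | intermediate
14 | lithium enolate of 13, lithium (2S,3R)-4-(2,2-dimethoxyethyl)-2-(3,4-dimethoxyphenyl)-3-methyl-2,3-dihydrofuran-5-olate | [Li]OC1=C(CC(OC)OC)[C@@H](C)[C@@H](c2ccc(OC)c(OC)c2)O1 | intermediate (not isolated)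
15 | (3S,4R,5S)-3-(2,2-dimethoxyethyl)-5-(3,4-dimethoxyphenyl)-4-methyl-3-(prop-2-en-1-yl)dihydrofuran-2(3H)-one | O=C1[C@@](CC=C)(CC(OC)OC)[C@@H](C)[C@@H](c2ccc(OC)c(OC)c2)O1 | intermediate
16 | (4S)-4-(2,2-dimethoxyethyl)-4-[(1S,2R)-1-(3,4-dimethoxyphenyl)-1-hydroxypropan-2-yl]hept-6-en-1-yn-3-one | C#CC(=O)[C@@](CC=C)(CC(OC)OC)[C@@H](C)[C@H](O)c1ccc(OC)c(OC)c1 | intermediate
17 | (4S)-4-(2,2-dimethoxyethyl)-4-[(1S,2R)-1-(3,4-dimethoxyphenyl)-1-(triethylsilyloxy)propan-2-yl]hept-6-en-1-yn-3-one | C#CC(=O)[C@@](CC=C)(CC(OC)OC)[C@@H](C)[C@H](O[Si](CC)(CC)CC)c1ccc(OC)c(OC)c1 | intermediate (not isolated)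
18 | 2,6-dimethylpyridinium triflate in which N carries the 1-methoxy carbon of the former acetal of 17, both epimers at that carbon | C#CC(=O)[C@@](CC=C)(CC(OC)[n+]1c(C)cccc1C)[C@@H](C)[C@H](O[Si](CC)(CC)CC)c1ccc(OC)c(OC)c1.[O-]S(=O)(=O)C(F)(F)F | intermediate (not isolated)
19 | (3S)-3-[(1S,2R)-1-(3,4-dimethoxyphenyl)-1-(triethylsilyloxy)propan-2-yl]-4-oxo-3-(prop-2-en-1-yl)hex-5-ynal | C#CC(=O)[C@@](CC=C)(CC=O)[C@@H](C)[C@H](O[Si](CC)(CC)CC)c1ccc(OC)c(OC)c1 | intermediate
20 | (3S,5Z)-3-[(1S,2R)-1-(3,4-dimethoxyphenyl)-1-(triethylsilyloxy)propan-2-yl]-6-iodo-4-oxo-3-(prop-2-en-1-yl)hex-5-enal | I/C=C\C(=O)[C@@](CC=C)(CC=O)[C@@H](C)[C@H](O[Si](CC)(CC)CC)c1ccc(OC)c(OC)c1 | intermediate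
21 | (4S,6S)-6-[(1S,2R)-1-(3,4-dimethoxyphenyl)-1-(triethylsilyloxy)propan-2-yl]-4-hydroxy-6-(prop-2-en-1-yl)cyclohex-2-en-1-one | C=CC[C@@]1([C@@H](C)[C@H](O[Si](CC)(CC)CC)c2ccc(OC)c(OC)c2)C[C@H](O)C=CC1=O | intermediate
22 | (4S,6S)-6-[(1S,2R)-1-(3,4-dimethoxyphenyl)-1-(triethylsilyloxy)propan-2-yl]-4-methoxy-6-(prop-2-en-1-yl)cyclohex-2-en-1-one | C=CC[C@@]1([C@@H](C)[C@H](O[Si](CC)(CC)CC)c2ccc(OC)c(OC)c2)C[C@H](OC)C=CC1=O | intermediate
23 | (4S,6S)-6-[(1S,2R)-1-(3,4-dimethoxyphenyl)-1-hydroxypropan-2-yl]-4-methoxy-6-(prop-2-en-1-yl)cyclohex-2-en-1-one | C=CC[C@@]1([C@@H](C)[C@H](O)c2ccc(OC)c(OC)c2)C[C@H](OC)C=CC1=O | target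

**Step count and risks**

Total steps: 12. Longest linear sequence: 12 steps, from 1 to 23.

Steps most likely to fail:

1. Step 10. What may go wrong: poor facial selectivity in the addition of the C3 vinylchromium to the C4 aldehyde, because the preference of the C7 side chain over allyl for the equatorial position at C6 may be small. The fallback sets out from 20. The cyclisation is run as in step 10, and the C4-epimeric alcohol F1 that forms beside 21 is separated. Its C4 centre is inverted in a Mitsunobu reaction (PPh3, DIAD, 4-nitrobenzoic acid, THF, 0 °C) to the (4S)-configured 4-nitrobenzoate F2. Methanolysis (K2CO3, MeOH, 0 °C) brings the route back at 21. The C4 configuration is then fixed by an SN2 inversion and not by the ring closure.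

2. Step 8. What may go wrong: silylation of the ring-closed hemiketal tautomer of 16 in place of the open-chain C8 carbinol, or capture of the oxocarbenium ion by the C8 oxygen, either of which ties up C1 or C4. The fallback sets out from lactone 15 and never passes through a free γ-hydroxy ketone. Aminolysis with Me2AlN(OMe)Me (from AlMe3 and MeNH(OMe)·HCl, CH2Cl2, 0 → 23 °C) should give the hydroxy Weinreb amide F3. Silylation without delay (TESCl, imidazole, DMF, 23 °C) gives the silyl ether Weinreb amide F4. Addition of HC≡CMgBr (THF, 0 °C) then delivers silyl ether acetal 17 as an isolated compound. The route is rejoined at 17, which is taken to 19 by the second stage of step 8 (TESOTf, 2,6-lutidine, CH2Cl2, 0 °C; then H2O).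

3. Step 5. What may go wrong: oxidative attack of ozone on the electron-rich dimethoxyarene in competition with cleavage of the alkene. The fallback sets out from lactone 8. Its lithium enolate 9 is alkylated directly with 2-bromo-1,1-dimethoxyethane (NaI, DMPU, THF, −78 → 23 °C), which installs the acetal arm without any oxidant and rejoins the route at 13; step 4 is then not needed.

**Further compounds**

F1 | step 10 | (4R,6S)-6-[(1S,2R)-1-(3,4-dimethoxyphenyl)-1-(triethylsilyloxy)propan-2-yl]-4-hydroxy-6-(prop-2-en-1-yl)cyclohex-2-en-1-one | C=CC[C@@]1([C@@H](C)[C@H](O[Si](CC)(CC)CC)c2ccc(OC)c(OC)c2)C[C@@H](O)C=CC1=O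
F2 | step 10 | 4-nitrobenzoate of 21, (1S,5S)-5-[(1S,2R)-1-(3,4-dimethoxyphenyl)-1-(triethylsilyloxy)propan-2-yl]-4-oxo-5-(prop-2-en-1-yl)cyclohex-2-en-1-yl 4-nitrobenzoate | C=CC[C@@]1([C@@H](C)[C@H](O[Si](CC)(CC)CC)c2ccc(OC)c(OC)c2)C[C@H](OC(=O)c2ccc(cc2)[N+](=O)[O-])C=CC1=O
F3 | step 8 | (2S)-2-(2,2-dimethoxyethyl)-2-[(1S,2R)-1-(3,4-dimethoxyphenyl)-1-hydroxypropan-2-yl]-N-methoxy-N-methylpent-4-enamide | CON(C)C(=O)[C@@](CC=C)(CC(OC)OC)[C@@H](C)[C@H](O)c1ccc(OC)c(OC)c1
F4 | step 8 | (2S)-2-(2,2-dimethoxyethyl)-2-[(1S,2R)-1-(3,4-dimethoxyphenyl)-1-(triethylsilyloxy)propan-2-yl]-N-methoxy-N-methylpent-4-enamide | CON(C)C(=O)[C@@](CC=C)(CC(OC)OC)[C@@H](C)[C@H](O[Si](CC)(CC)CC)c1ccc(OC)c(OC)c1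
F0 | step 5 | none | none
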